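Amounts first. The flask holds Za (monomer) at 0.40 M, with Zc (initiator) at 1.8 mol% of it. Each Zc that reacts begins one chain, so chains begun cannot exceed the Zc charged. Zb is monomer in chains, Zd the living end, and Ze consumes Za into Zg.

the same everywhere: Zc 1.8 mol%
- violet: Za 0.40 M; Ze 8 mM; the very flask that is asked about, followed so far
- blue: Za 0.20 M; Ze 8 mM; run made earlier
- flask: Za 0.40 M; Ze 8.00 mM; time 2.0 min

| run | time / s | Zb / % | Za / % |
|---|---|---|---|
| violet | 10.0 | 3.8 | 96.5 |
| violet | 12.0 | 3.5 | 95.7 |
| violet | 25.0 | 6.2 | 91.5 |
| blue | 25.0 | 3.1 | 94.5 |
| blue | 50.0 | 4.3 | 89.8 |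
| blue | 80.0 | 11.4 | 85.2 |
| blue | 90.0 | 12.4 | 85.0 |
| blue | 120 | 13.5 | 82.5 |

(readings scatter by 1 percentage point)

* whether the average number of monomer units in a chain (chains begun, living or dead) reaches 10 by 2.0 min (yes / no)
* average number of monomer units in a chain (chains begun, living or dead) at 2.0 min

- the average divides the monomer in chains by the number of chains begun, living and dead together
- candidate steps: Za + Zc -> Zd + Zb; Za + Zd -> Zb + Zd; Ze + Za -> Zg; 2 Zd -> Zf
- the earlier runs do not show the number of chains; that part of a forecast is a guess

I treated the chain count as a correction on the large quantity, Zb. If every Zc began a chain, length 10 takes Zb at 18.0% of the charge: the sure yield, past which that length is certain.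

From above, violet read twice blue at 25.0 s. Holding that ratio to 120 s gives Zb of 27.0%, or length 15.0 with every Zc counted.

From below, the candidate steps are all bimolecular, so doubling Za and Zc at one loading roughly doubles the clock; the match is not exact, since Ze stood at 8 mM in both runs, a smaller fraction of violet's Za. I took violet to reach about blue's final 13.5% halfway through, and I allowed one more of blue's last gains, 2.1 percentage points. That gives Zb of 15.6%, or length 8.67.

The sure yield lies inside this Zb range, so the range gives no firm answer, but each Zc left unused takes one chain off the divisor and raises the length. I said yes.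

The forecast said yes, with 11.5, inside my bracket, and cautioned: “Chain count is a guess; slower initiation would raise dp.”

The flask gave yes and 17.4, above the forecast and above the top of my bracket, with Zb at 24.3%, past the sure yield.

Za + Zc → Zd + Zb (k = 0.0370 M⁻¹ s⁻¹); Za + Zd → Zb + Zd, rate k2*[Zd]*[Za] (k = 4.50 M⁻¹ s⁻¹); Ze + Za → Zg (k = 2.50 M⁻¹ s⁻¹); 2 Zd → Zf (k = 83.0 M⁻¹ s⁻¹) Zc's half-life by initiation at that time was 1.1 min, against 2.0 min elapsed, and 22% of its charge remained, so the sure yield for the chains actually begun shrinks to 14.0%.

Readings and results were computed for substances that don't exist, noise included.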